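Time comes first: a run of 2.0 h means little until I hold it against the clocks inside the flask.

| flask | starting material | partner | protic impurity | time | remark |
|---|---|---|---|---|---|
| Friday's | 0.14 M | 0.280 M (fed, over 1.60 h) | 2.80 mM | 2.0 h | all but partner at the start; partner goes in evenly over 1.60 h, the run ends at 2.0 h |
| Thursday's | 0.14 M (fed, over 1.60 h) | 0.280 M | 2.80 mM | 2.0 h | a stirred flask in which starting material is dosed at a steady rate over 1.60 h without added volume, worked up at 2.0 h |
| Tuesday's | 0.14 M | 0.280 M | 2.80 mM | 2.0 h | a closed flask charged with all of it at once and left for 2.0 h |
| Sunday's | 0.14 M | 0.280 M | 2.80 mM |  | one stirred flow tank at steady state, fed with the mixture as stated, mean residence time 2.0 h |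

    starting material + partner ⇌ target + by-product (K1 = 0.441, k1 = 1.57 M⁻¹ min⁻¹)
    target ⇌ isomer of the product (K2 = 0.829, k2 = 0.0684 min⁻¹)
    starting material + protic impurity → quenched substrate (k3 = 14.1 M⁻¹ min⁻¹)

- the stated concentrations are those of everything mixed, before any reaction; amounts are the same in each set-up
- the feed brings no volume worth counting
- run time (Friday's): 2.0 h

- the set-up with the highest amount of target at the outlet or at the end, in percent of the starting material put in ("none" if the first two lie within 2 percentage points) (Friday's / Thursday's / Tuesday's / Sunday's / none)
- amount of target at the outlet or at the end, in percent of the starting material put in, Friday's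
- amount of target at the outlet or at the end, in percent of the starting material put in, Thursday's
- amount of target at the outlet or at the end, in percent of the starting material put in, Tuesday's
- amount of target at the outlet or at the end, in percent of the starting material put in, Sunday's

At Tuesday's charge, the partner takes starting material ten times faster than the protic impurity does. But the impurity's pseudo-first-order lifetime there is 0.507 min, shorter than the run, so I strike its 2.80 mM from the charge and keep 0.137 M of starting material, a step I test below. I call the second step's clock the isomer clock: the relaxation time, one over the sum of the second step's forward and back constants, 6.63 min. The forward half-life of the first step, 1.6 min at Tuesday's charge, is shorter than that clock.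

The 24.0 min after dosing in Friday's and Thursday's flasks are 3.62 clocks, which leaves 2.67 % of any gap in the second step, and Tuesday's flask has the whole 2.0 h, so I treat Friday's, Thursday's and Tuesday's alike as equilibrated. Target then holds 0.547 of the product pool, target plus isomer. The first step's constant divided by that share gives 0.807, and the quadratic gives a pool of 0.0877 M. That makes 34.2 % target. The drift passes the test: at the 0.0493 M of starting material I reckon to be left, the impurity's lifetime is 1.43 min, still shorter than the time after dosing.

The weak link is Sunday's tank, where the outlet also removes isomer. Reforged with the washout rate added to the clock, the share becomes 0.570, and the same quadratic gives 35.4 %.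

The forecast says 34.3 %, 34.3 %, 34.2 % and 35 %, best none, holding that “all three flask set-ups finish essentially at the same overall equilibrium”. For Sunday's tank, my 35.4 % is higher than the forecast's.

The simulation gives 34.3 %, 34.3 %, 34.2 % and 35.0 %, best none.

Tuesday's run lasts 18.1 isomer clocks, and the forward half-life of target by the second step alone, 0.17 h, is short against 2.0 h. Tuesday's reading at 20.0 h is 34.2 %. In Sunday's tank the washout rate of 0.008333 min⁻¹ is slower than the clock's 0.151 min⁻¹, and the reading lies 0.40 percentage points under my reforged figure, with 0.0514 M of starting material in the tank.

The numbers of this flask stand for no real mixture; the flask was simulated.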